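Everything rests on one cationic cascade that converts a monocyclic vinylcyclobutane into the tricyclic cage. It exploits the cyclopentane C16–C17–C18–C20–C21, fused through the oxygen-bearing C16 and its neighbour C21 to the lactone-bridged bicyclooctane: the imprint of a cyclobutylcarbinyl cation at C21 that has expanded and been trapped at C16 by the C13 carboxyl. In one operation C22 of a (Z)-alkene attacks the C12 ketone, C20 shifts from C16 to C21 and O15–C16 closes, giving three rings and four stereocentres. The precursor is a tert-butyl α-keto ester with an (R)-silyloxy group at C27, tethered to a 3-silyloxycyclobutane that carries the (Z)-3-aryloxypropenyl group cis to O19.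

Key step: step 11

Remark: atom numbers are those of the target SMILES; TBS = tert-butyldimethylsilyl, TMS = trimethylsilyl.
Assumption: in step 7 the (S,S)-ProPhenol/n-Bu2Mg catalyst is taken to give the (R)-carbinol at C27; if the sense of induction is the opposite one, the (R,R)-ligand is used.
Assumption: compound 1 is bought as the cis/trans mixture, which is immaterial because C16 becomes planar in step 2.

Step 1
Reactants: 1 methyl 3-hydroxycyclobutane-1-carboxylate
Product: 2 methyl 3-(TBS-oxy)cyclobutane-1-carboxylate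
Conditions: TBSCl, imidazole, DMF, rt
Reagents that add atoms: tert-butyldimethylsilyl chloride, CC(C)(C)[Si](C)(C)Cl
Why: Silylation of the secondary alcohol (TBSCl/imidazole) should be routine, and the C16 configuration of either isomer is erased on enolisation in step 2.

Step 2
Reactants: 2 methyl 3-(TBS-oxy)cyclobutane-1-carboxylate; 3 allyl bromide
Product: 5 methyl 1-allyl-3-(TBS-oxy)cyclobutane-1-carboxylate (allyl trans to the silyloxy group), via lithium enolate 4 (not isolated)
Conditions: LiN(i-Pr)2, THF, −78 °C; then 3, DMPU, −78 to −20 °C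
Reagents that add atoms: none
Why: Ester enolate alkylation, in which the allyl group should enter the planar enolate on the ring face away from the transannular C18 silyloxy group, leaving the ester carbon (future C21) cis to O19 and C26 trans; the minor isomer would be removed by chromatography.

Step 3
Reactants: 5 methyl 1-allyl-3-(TBS-oxy)cyclobutane-1-carboxylate
Product: 7 1-allyl-1-ethynyl-3-(TBS-oxy)cyclobutane (ethynyl cis to the silyloxy group), via cyclobutanecarbaldehyde 6 (not isolated)
Conditions: i-Bu2AlH (1.1 equiv), CH2Cl2, −78 °C; then MeOH, dimethyl (1-diazo-2-oxopropyl)phosphonate, K2CO3, −78 °C to rt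
Reagents that add atoms: dimethyl (1-diazo-2-oxopropyl)phosphonate, CC(=O)C(=[N+]=[N-])P(=O)(OC)OC
Why: Half-reduction of the hindered α-quaternary ester to the aluminium hemiacetal, then Ohira–Bestmann (Seyferth–Gilbert) homologation of the aldehyde set free by methanol, should give the terminal alkyne with the new carbon as C22; the aldehyde has no α-hydrogen and cannot epimerise.

Step 4
Reactants: 7 1-allyl-1-ethynyl-3-(TBS-oxy)cyclobutane
Product: 9 3-[1-allyl-3-(TBS-oxy)cyclobutyl]prop-2-yn-1-ol, via lithium acetylide 8 (not isolated)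
Conditions: n-BuLi, THF, −78 °C; then (CH2O)n, −78 °C to rt
Reagents that add atoms: paraformaldehyde (formaldehyde), C=O
Why: Addition of the lithium acetylide to formaldehyde should install C23 as a primary propargylic alcohol.

Step 5
Reactants: 9 3-[1-allyl-3-(TBS-oxy)cyclobutyl]prop-2-yn-1-ol
Product: 10 1-allyl-1-[3-(4-methoxyphenoxy)prop-1-ynyl]-3-(TBS-oxy)cyclobutane
Conditions: 4-methoxyphenol, PPh3, DIAD, THF, 0 °C to rt
Reagents that add atoms: 4-methoxyphenol, COc1ccc(O)cc1
Why: Mitsunobu etherification of the primary alcohol with the phenol; an aryl ether is chosen for C23 because its oxygen is a far weaker donor than a benzylic ether oxygen and cannot be lost as a stabilised benzyl cation, so it should neither capture the C16 cation nor be cleaved by the Lewis acid in step 11.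

Step 6
Reactants: 10 1-allyl-1-[3-(4-methoxyphenoxy)prop-1-ynyl]-3-(TBS-oxy)cyclobutane
Product: 11 2-{1-[3-(4-methoxyphenoxy)prop-1-ynyl]-3-(TBS-oxy)cyclobutyl}acetaldehyde
Conditions: OsO4 (2 mol%), NaIO4, 2,6-lutidine, dioxane/H2O, rt
Reagents that add atoms: sodium periodate (oxygen delivered through catalytic OsO4), [Na+].[O-]I(=O)(=O)=O
Why: Lemieux–Johnson cleavage (OsO4-catalysed dihydroxylation, periodate scission) of the terminal alkene to the C27 aldehyde; the internal alkyne and the aryl ether should be inert, which is why ozone is avoided.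

Step 7
Reactants: 11 2-{1-[3-(4-methoxyphenoxy)prop-1-ynyl]-3-(TBS-oxy)cyclobutyl}acetaldehyde; 12 tert-butyl diazoacetate
Product: 13 tert-butyl (3R)-2-diazo-3-hydroxy-4-{1-[3-(4-methoxyphenoxy)prop-1-ynyl]-3-(TBS-oxy)cyclobutyl}butanoate
Conditions: n-Bu2Mg (10 mol%), (S,S)-ProPhenol (5 mol%), cis-cyclopentane-1,2-diol (5 mol%), THF, −20 °C
Reagents that add atoms: none
Why: Magnesium–ProPhenol-catalysed asymmetric aldol addition of the diazoacetate to an unbranched aliphatic aldehyde; the catalyst alone should set C27 as (R), since the cyclobutane has a mirror plane and exerts no bias.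

Step 8
Reactants: 13 tert-butyl (3R)-2-diazo-3-hydroxy-4-{cyclobutyl}butanoate
Product: 14 tert-butyl (3R)-2-diazo-3-(TBS-oxy)-4-{1-[3-(4-methoxyphenoxy)prop-1-ynyl]-3-(TBS-oxy)cyclobutyl}butanoate
Conditions: TBSOTf, 2,6-lutidine, CH2Cl2, −78 °C
Reagents that add atoms: tert-butyldimethylsilyl triflate, CC(C)(C)[Si](C)(C)OS(=O)(=O)C(F)(F)F
Why: Silylation of the hindered secondary carbinol with the silyl triflate; the fully substituted diazo carbon carries no hydrogen that could be silylated.

Step 9
Reactants: 14 tert-butyl (3R)-2-diazo-3-(TBS-oxy)butanoate derivative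
Product: 15 tert-butyl (3R)-2-oxo-3-(TBS-oxy)-4-{1-[3-(4-methoxyphenoxy)prop-1-ynyl]-3-(TBS-oxy)cyclobutyl}butanoate
Conditions: dimethyldioxirane (acetone solution), CH2Cl2, 0 °C
Reagents that add atoms: dimethyldioxirane, CC1(C)OO1
Why: Oxygen transfer from the dioxirane to the diazo carbon with loss of N2 is the established way from α-diazo esters to α-keto esters; the alkyne and the aryl ether react far more slowly at 0 °C.

Step 10
Reactants: 15 alkynyl α-keto ester
Product: 16 tert-butyl (3R)-2-oxo-3-(TBS-oxy)-4-{1-[(Z)-3-(4-methoxyphenoxy)prop-1-enyl]-3-(TBS-oxy)cyclobutyl}butanoate (alkenyl cis to O19)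
Conditions: H2 (1 atm), Pd/CaCO3 poisoned with Pb(OAc)2, quinoline, EtOAc, rt
Reagents that add atoms: none
Why: Lindlar semihydrogenation (syn addition of H2) should give the (Z)-alkene; ketone and aryl ether are not reduced over the poisoned catalyst, and uptake is stopped at one equivalent.

Step 11
Reactants: 16 (Z)-alkenyl cyclobutane α-keto ester
Product: 18 tricyclic cage lactone with free O11–H; 4-methoxyphenoxymethyl on C22; TBS ethers on O19 and O28, via tertiary C16 cation 17 (not isolated)
Conditions: Me2AlCl (2.2 equiv), CH2Cl2 (0.01 M), −78 to −40 °C; aqueous potassium sodium tartrate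
Reagents that add atoms: none
Why: Proposed new method: Me2AlCl chelates the C12/C13 dicarbonyl, C22 of the (Z)-alkene attacks C12 (6-endo-trig Prins closure of the carbocycle C12–C22–C21–C16–C26–C27) while the cyclobutane bond C16–C20, antiperiplanar to the forming bond, shifts to C21 (a 1,2-shift that enlarges the ring to the cyclopentane C16–C17–C18–C20–C21 and releases strain), and the tertiary cation 17 is captured at C16 by the ester carbonyl (six-membered lactone C13–O15–C16, completing the bicyclooctane) with loss of 2-methylpropene, the released proton being destroyed by an Al–CH3 bond. The closest known chemistry is the Prins–pinacol cascade and cation–olefin cyclisation ended by a cyclobutylcarbinyl-to-cyclopentyl shift. C22 and C21 follow from anti addition across the (Z)-alkene, which places C23 and C20 cis, and O19, cis to the alkenyl group on the cyclobutane, ends cis to H21. C12 is set against C27 in a chair-like closure with the C27 silyloxy group equatorial and antiperiplanar to the incoming C22 (polar Felkin–Anh), the aluminium-bound O11 axial and the chelated ester equatorial, so that C13 is cis to C23 and trans to O28; C16 needs no control of its own, because after the C12 end of the chair has flipped the ester can reach only the lobe that C20 has left. The step needs attack through C22 and not C21, secured because positive charge at C21 is carried by the cyclobutane bond whereas C22 lies next to the C23 oxygen, and it needs capture of C16 by the ester rather than by O23, O11 or proton loss: O23 is a weakly basic aryl ether without a labile group, and a bridged ether formed by O11 should re-ionise under the Lewis acid and drain into the lactone, whose formation is irreversible.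

Step 12
Reactants: 18 cage lactone with the C23 aryl ether
Product: 19 cage lactone with free C23–OH and O11–H; TBS ethers on O19 and O28
Conditions: (NH4)2Ce(NO3)6, MeCN/H2O (4:1), 0 °C
Reagents that add atoms: none
Why: Oxidative cleavage of the 4-methoxyphenyl ether by tetravalent cerium (the arene leaves as benzoquinone) should free the C23 alcohol; silyl ethers, lactone and the tertiary alcohol tolerate the short exposure at 0 °C.

Step 13
Reactants: 19 cage lactone with free C23–OH
Product: 20 cage lactone C23 aldehyde with free O11–H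
Conditions: Dess–Martin periodinane, CH2Cl2, 0 °C to rt
Reagents that add atoms: none
Why: Dess–Martin oxidation of the primary alcohol to the aldehyde; the tertiary O11–H cannot be oxidised and the neutral medium should leave C22 untouched.

Step 14
Reactants: 20 cage lactone C23 aldehyde
Product: 21 cage lactone C23 aldehyde with O11–TMS
Conditions: N-(trimethylsilyl)imidazole, CH2Cl2, rt
Reagents that add atoms: N-(trimethylsilyl)imidazole, C[Si](C)(C)n1ccnc1
Why: Neutral silylation of the exposed bridgehead hydroxyl; it blocks formation of the O11 alkoxide, which under the basic conditions of step 15 could open the C12–C22 bond by retro-aldol reaction.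

Step 15
Reactants: 21 cage lactone C23 aldehyde with O11–TMS
Product: 22 cage lactone with the (Z)-2-iodoprop-1-enyl group on C22 (iodine cis to C22) and O11–TMS
Conditions: ethyltriphenylphosphonium iodide, n-BuLi, THF, rt; iodine, −78 °C; NaN(SiMe3)2, −20 °C; then 21, −78 to −20 °C
Reagents that add atoms: ethyltriphenylphosphonium iodide, CC[P+](c1ccccc1)(c1ccccc1)c1ccccc1.[I-]; iodine, [I][I]
Why: Stork–Zhao Wittig olefination with the α-iodo ylide should give the (Z)-2-iodoalkene with iodine cis to C22, which introduces C24 and C25 and places the future C10 on the side of O11.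

Step 16
Reactants: 22 (Z)-alkenyl iodide
Product: 24 cage lactone with the fused 2-methoxy-3-methyl-2H-pyran (methyl acetal at C10; both anomers), via (Z)-enal 23 (not isolated)
Conditions: Pd(PPh3)4 (5 mol%), CO (1 atm), n-Bu3SnH (slow addition), THF, 50 °C; then MeOH, pyridinium p-toluenesulfonate, rt
Reagents that add atoms: carbon monoxide, [C-]#[O+]; methanol, CO
Why: Palladium-catalysed reductive carbonylation of the alkenyl iodide (formylation with CO and the tin hydride) keeps the alkene geometry; in acidic methanol the trimethylsilyl ether is solvolysed, O11 adds to the cis aldehyde and the lactol is fixed as its methyl acetal, so C10 reaches the aldehyde level without any hydride reagent that could attack the C13 lactone.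

Step 17
Reactants: 25 1-nonyne
Product: 27 potassium (E)-non-1-enyltrifluoroborate, via alkenyl catecholboronate 26 (not isolated)
Conditions: catecholborane, neat, 70 °C; then KHF2, MeOH/H2O, rt
Reagents that add atoms: catecholborane, B1Oc2ccccc2O1; potassium hydrogen difluoride, [K+].F[H-]F
Why: syn-Hydroboration of the terminal alkyne with catecholborane gives the (E)-alkenylboronate, which KHF2 converts into the stable trifluoroborate.

Step 18
Reactants: 24 methyl acetal; 27 potassium (E)-non-1-enyltrifluoroborate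
Product: 28 bis-TBS ether (O19, O28) of the target
Conditions: BF3·OEt2, CH2Cl2/MeCN, −78 to −40 °C; cold NaHCO3 quench
Reagents that add atoms: none
Why: BF3 ionises the allylic acetal to the cyclic oxocarbenium ion and turns the trifluoroborate into the alkenyldifluoroborane that adds at C10 (known addition of organotrifluoroborates to acetals, a Ferrier-type C-glycosylation); the cage locks the half-chair of the dihydropyran, so attack along the pseudo-axial trajectory, on the face of the C13 bridge and anti to the pseudo-equatorial C27, should set C10 with the (E)-nonenyl group pseudo-axial as in the target, and the cold quench keeps the doubly allylic ether from re-ionising.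

Step 19
Reactants: 28 bis-TBS ether of the target
Product: 29 CNP0127096.1
Conditions: n-Bu4NF, AcOH, THF, 0 °C to rt
Reagents that add atoms: none
Why: Fluoride cleaves both secondary silyl ethers; the acetic acid buffer protects the lactone from basic fluoride, and no strong acid is present that could ionise the doubly allylic C10–O11 bond.

Compound list
1 | methyl 3-hydroxycyclobutane-1-carboxylate (commercial cis/trans mixture) | COC(=O)C1CC(O)C1 | starting material
2 | methyl 3-(TBS-oxy)cyclobutane-1-carboxylate (cis/trans mixture) | COC(=O)C1CC(O[Si](C)(C)C(C)(C)C)C1 | intermediate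
3 | allyl bromide | C=CCBr | starting material
4 | lithium enolate of 2 | COC(O[Li])=C1CC(O[Si](C)(C)C(C)(C)C)C1 | intermediate (not isolated)
5 | methyl 1-allyl-3-(TBS-oxy)cyclobutane-1-carboxylate; allyl trans and ester cis to the silyloxy group | C=CC[C@@]1(C(=O)OC)C[C@H](O[Si](C)(C)C(C)(C)C)C1 | intermediate
6 | 1-allyl-3-(TBS-oxy)cyclobutane-1-carbaldehyde; formyl cis to the silyloxy group | C=CC[C@@]1(C=O)C[C@H](O[Si](C)(C)C(C)(C)C)C1 | intermediate (not isolated)
7 | 1-allyl-1-ethynyl-3-(TBS-oxy)cyclobutane; ethynyl cis to the silyloxy group | C=CC[C@@]1(C#C)C[C@H](O[Si](C)(C)C(C)(C)C)C1 | intermediate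
8 | lithium acetylide of 7 | C=CC[C@@]1(C#C[Li])C[C@H](O[Si](C)(C)C(C)(C)C)C1 | intermediate (not isolated)
9 | 3-[1-allyl-3-(TBS-oxy)cyclobutyl]prop-2-yn-1-ol; alkynyl cis to the silyloxy group | C=CC[C@@]1(C#CCO)C[C@H](O[Si](C)(C)C(C)(C)C)C1 | intermediate
10 | 1-allyl-1-[3-(4-methoxyphenoxy)prop-1-ynyl]-3-(TBS-oxy)cyclobutane; alkynyl cis to the silyloxy group | C=CC[C@@]1(C#CCOc2ccc(OC)cc2)C[C@H](O[Si](C)(C)C(C)(C)C)C1 | intermediate
11 | 2-{1-[3-(4-methoxyphenoxy)prop-1-ynyl]-3-(TBS-oxy)cyclobutyl}acetaldehyde | O=CC[C@@]1(C#CCOc2ccc(OC)cc2)C[C@H](O[Si](C)(C)C(C)(C)C)C1 | intermediate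
12 | tert-butyl diazoacetate | CC(C)(C)OC(=O)C=[N+]=[N-] | starting material
13 | tert-butyl (3R)-2-diazo-3-hydroxy-4-{1-[3-(4-methoxyphenoxy)prop-1-ynyl]-3-(TBS-oxy)cyclobutyl}butanoate | CC(C)(C)OC(=O)C(=[N+]=[N-])[C@H](O)C[C@@]1(C#CCOc2ccc(OC)cc2)C[C@H](O[Si](C)(C)C(C)(C)C)C1 | intermediate
14 | tert-butyl (3R)-2-diazo-3-(TBS-oxy)-4-{1-[3-(4-methoxyphenoxy)prop-1-ynyl]-3-(TBS-oxy)cyclobutyl}butanoate | CC(C)(C)OC(=O)C(=[N+]=[N-])[C@H](O[Si](C)(C)C(C)(C)C)C[C@@]1(C#CCOc2ccc(OC)cc2)C[C@H](O[Si](C)(C)C(C)(C)C)C1 | intermediate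
15 | tert-butyl (3R)-2-oxo-3-(TBS-oxy)-4-{1-[3-(4-methoxyphenoxy)prop-1-ynyl]-3-(TBS-oxy)cyclobutyl}butanoate | CC(C)(C)OC(=O)C(=O)[C@H](O[Si](C)(C)C(C)(C)C)C[C@@]1(C#CCOc2ccc(OC)cc2)C[C@H](O[Si](C)(C)C(C)(C)C)C1 | intermediate
16 | tert-butyl (3R)-2-oxo-3-(TBS-oxy)-4-{1-[(Z)-3-(4-methoxyphenoxy)prop-1-enyl]-3-(TBS-oxy)cyclobutyl}butanoate; alkenyl cis to O19 (precursor of the key step) | CC(C)(C)OC(=O)C(=O)[C@H](O[Si](C)(C)C(C)(C)C)C[C@@]1(/C=C\COc2ccc(OC)cc2)C[C@H](O[Si](C)(C)C(C)(C)C)C1 | intermediate
17 | tertiary C16 cyclopentyl cation after Prins closure and ring expansion, O11 bound as chlorodimethylaluminate (zwitterion) | C[Al-](C)(Cl)O[C@@]2(C(=O)OC(C)(C)C)[C@H](COc1ccc(OC)cc1)[C@@H]3C[C@@H](O[Si](C)(C)C(C)(C)C)C[C+]3C[C@H]2O[Si](C)(C)C(C)(C)C | intermediate (not isolated)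
18 | tricyclic cage lactone (C13 lactone bridging C12 and C16, cyclopentane fused at C16–C21); O11–H, C22–CH2O(4-methoxyphenyl), O19–TBS, O28–TBS; configuration at C12, C16, C18, C21, C22, C27 as in the target (product of the key step) | O[C@@]23C(=O)O[C@]4(C[C@H](O[Si](C)(C)C(C)(C)C)C[C@H]4[C@H]2COc1ccc(OC)cc1)C[C@H]3O[Si](C)(C)C(C)(C)C | intermediate
19 | cage lactone with free C23–OH and O11–H; O19–TBS, O28–TBS | O[C@@]23C(=O)O[C@]4(C[C@H](O[Si](C)(C)C(C)(C)C)C[C@H]4[C@H]2CO)C[C@H]3O[Si](C)(C)C(C)(C)C | intermediate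
20 | cage lactone C23 aldehyde with free O11–H | O[C@@]23C(=O)O[C@]4(C[C@H](O[Si](C)(C)C(C)(C)C)C[C@H]4[C@H]2C=O)C[C@H]3O[Si](C)(C)C(C)(C)C | intermediate
21 | cage lactone C23 aldehyde with O11–TMS | C[Si](C)(C)O[C@@]23C(=O)O[C@]4(C[C@H](O[Si](C)(C)C(C)(C)C)C[C@H]4[C@H]2C=O)C[C@H]3O[Si](C)(C)C(C)(C)C | intermediate
22 | cage lactone with (Z)-2-iodoprop-1-enyl on C22 (iodine cis to C22), O11–TMS | C[Si](C)(C)O[C@@]23C(=O)O[C@]4(C[C@H](O[Si](C)(C)C(C)(C)C)C[C@H]4[C@H]2/C=C(/C)I)C[C@H]3O[Si](C)(C)C(C)(C)C | intermediate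
23 | cage lactone with (Z)-2-methyl-3-oxoprop-1-enyl on C22 (C10 aldehyde cis to C22), O11–TMS | C[Si](C)(C)O[C@@]23C(=O)O[C@]4(C[C@H](O[Si](C)(C)C(C)(C)C)C[C@H]4[C@H]2/C=C(/C)C=O)C[C@H]3O[Si](C)(C)C(C)(C)C | intermediate (not isolated)
24 | cage lactone with the fused 3-methyl-2H-pyran, C10 methyl acetal (both anomers) | COC1O[C@@]23C(=O)O[C@]4(C[C@H](O[Si](C)(C)C(C)(C)C)C[C@H]4[C@H]2C=C1C)C[C@H]3O[Si](C)(C)C(C)(C)C | intermediate
25 | 1-nonyne | CCCCCCCC#C | starting material
26 | 2-[(E)-non-1-enyl]-1,3,2-benzodioxaborole | CCCCCCC/C=C/B1Oc2ccccc2O1 | intermediate (not isolated)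
27 | potassium (E)-non-1-enyltrifluoroborate | CCCCCCC/C=C/[B-](F)(F)F.[K+] | intermediate
28 | O19,O28-bis-TBS ether of the target | CCCCCCC/C=C/[C@H]1O[C@@]23C(=O)O[C@]4(C[C@H](O[Si](C)(C)C(C)(C)C)C[C@H]4[C@H]2C=C1C)C[C@H]3O[Si](C)(C)C(C)(C)C | intermediate
29 | CNP0127096.1 | CCCCCCC/C=C/[C@H]1O[C@@]23C(=O)O[C@]4(C[C@H](O)C[C@H]4[C@H]2C=C1C)C[C@H]3O | target

Total step count: 19. Longest linear sequence: 18 steps (1 to 16, then 18 and 19); step 17 prepares the side-chain reagent.

Steps most likely to fail

1. Step 11 (proposed new method). What may go wrong: the C16 cation is lost by proton loss or is intercepted by the aluminium alkoxide at O11 before the ester closes; the closure runs through the chair with the ester axial and gives the wrong face at C12; methyl transfer from aluminium to the activated ketone outruns the closure. Fallback, known reactions only, from alkyne 7 back to 18: the three bonds are made in separate operations. Compound 7 is carried through the chemistry of steps 6 to 9 (alkene cleavage to the aldehyde F1, asymmetric diazoacetate aldol with 12 to the diazo alcohol F2, silylation to the silyl ether F3, dimethyldioxirane oxidation to the ethynyl keto ester F4) and semihydrogenated over the Lindlar catalyst to the vinyl keto ester F5. 2-Bromoallyl 4-methoxyphenyl ether F6, from 2,3-dibromopropene and 4-methoxyphenol (K2CO3, acetone), is added to the C12 ketone under Nozaki–Hiyama–Kishi conditions (CrCl2, NiCl2 cat., DMSO); Felkin–Anh addition anti to the C27 silyloxy group should give the tertiary alcohol F7. Ring-closing metathesis (second-generation Hoveyda–Grubbs catalyst, toluene, 80 °C) closes the carbocycle as the spiro cyclohexene F8 with the C21=C22 double bond. Tamao's directed hydrosilylation then sets C22 and C21: O11 is converted with (HMe2Si)2NH into the dimethylsilyl ether F9, Pt2[(CH2=CHSiMe2)2O]3 delivers silicon to C21 and hydrogen to C22 from the O11 face (cyclic siloxane F10), and H2O2/KF/KHCO3 gives the diol F11 with the C21 hydroxyl trans to C23. Tf2O and 2,6-di-tert-butyl-4-methylpyridine convert the C21 hydroxyl into the triflate F12, which ionises with Wagner–Meerwein shift of C20 from C16 to C21 (inversion at C21, C20 cis to C23); the tertiary C16 cation is captured by the tert-butyl ester with loss of 2-methylpropene, giving 18.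

2. Step 18. What may go wrong: attack on the oxocarbenium face anti to the C13 bridge (wrong configuration at C10), attack at C23 with allylic transposition, or re-ionisation of the product with epimerisation. Fallback from iodide 22 back to 28, in which the roles of nucleophile and substituent are exchanged: Nozaki–Hiyama–Kishi coupling of 22 with commercial (E)-dec-2-enal (CrCl2, NiCl2 cat.) gives the bis-allylic alcohol F13 (both C10 epimers), Dess–Martin oxidation gives the cross-conjugated dienone F14, and pyridinium p-toluenesulfonate in methanol removes the trimethylsilyl group and closes the methyl ketal F15. Reduction with Et3SiH and BF3·OEt2 at −78 °C (known silane reduction of cyclic ketals through the oxocarbenium ion) then brings in hydrogen as the external nucleophile; if external nucleophiles prefer the face anti to the C13 bridge, hydride enters there and leaves the nonenyl group on the C13 face, as the target requires.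

3. Step 15. What may go wrong: slow addition of the bulky ylide to the hindered aldehyde, epimerisation at C22 by the basic ylide, erosion of the Z selectivity. Fallback from aldehyde 21 back to 24 without a basic ylide: Ramirez olefination (CBr4, PPh3, Et3N, CH2Cl2, 0 °C) gives the 1,1-dibromoalkene F16; palladium-catalysed Negishi coupling with Me2Zn (PdCl2(DPEphos), THF) replaces selectively the bromine trans to C22 and gives the (Z)-2-bromoalkene F17, which is formylated and acetalised under the conditions of step 16 to give 24.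

Further compounds
F1 | step 11 | 2-[1-ethynyl-3-(TBS-oxy)cyclobutyl]acetaldehyde; ethynyl cis to the silyloxy group | O=CC[C@@]1(C#C)C[C@H](O[Si](C)(C)C(C)(C)C)C1
F2 | step 11 | tert-butyl (3R)-2-diazo-4-[1-ethynyl-3-(TBS-oxy)cyclobutyl]-3-hydroxybutanoate | CC(C)(C)OC(=O)C(=[N+]=[N-])[C@H](O)C[C@@]1(C#C)C[C@H](O[Si](C)(C)C(C)(C)C)C1
F3 | step 11 | tert-butyl (3R)-2-diazo-4-[1-ethynyl-3-(TBS-oxy)cyclobutyl]-3-(TBS-oxy)butanoate | CC(C)(C)OC(=O)C(=[N+]=[N-])[C@H](O[Si](C)(C)C(C)(C)C)C[C@@]1(C#C)C[C@H](O[Si](C)(C)C(C)(C)C)C1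
F4 | step 11 | tert-butyl (3R)-4-[1-ethynyl-3-(TBS-oxy)cyclobutyl]-2-oxo-3-(TBS-oxy)butanoate | CC(C)(C)OC(=O)C(=O)[C@H](O[Si](C)(C)C(C)(C)C)C[C@@]1(C#C)C[C@H](O[Si](C)(C)C(C)(C)C)C1
F5 | step 11 | tert-butyl (3R)-2-oxo-3-(TBS-oxy)-4-[3-(TBS-oxy)-1-vinylcyclobutyl]butanoate; vinyl cis to O19 | CC(C)(C)OC(=O)C(=O)[C@H](O[Si](C)(C)C(C)(C)C)C[C@@]1(C=C)C[C@H](O[Si](C)(C)C(C)(C)C)C1
F6 | step 11 | 2-bromoallyl 4-methoxyphenyl ether | C=C(Br)COc1ccc(OC)cc1
F7 | step 11 | tertiary alcohol from addition of the 3-(4-methoxyphenoxy)prop-1-en-2-yl group to C12 of F5 | CC(C)(C)OC(=O)[C@](O)(C(=C)COc1ccc(OC)cc1)[C@H](O[Si](C)(C)C(C)(C)C)C[C@@]2(C=C)C[C@H](O[Si](C)(C)C(C)(C)C)C2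
F8 | step 11 | spiro[3.5]nonene with C21=C22 in the six-membered ring; C12 hydroxy ester, C22 aryloxymethyl, O19–TBS, O28–TBS | O[C@@]1(C(=O)OC(C)(C)C)C(COc2ccc(OC)cc2)=C[C@@]3(C[C@H](O[Si](C)(C)C(C)(C)C)C3)C[C@H]1O[Si](C)(C)C(C)(C)C
F9 | step 11 | O11-dimethylsilyl ether of F8 | C[SiH](C)O[C@@]1(C(=O)OC(C)(C)C)C(COc2ccc(OC)cc2)=C[C@@]3(C[C@H](O[Si](C)(C)C(C)(C)C)C3)C[C@H]1O[Si](C)(C)C(C)(C)C
F10 | step 11 | cyclic siloxane with Si bridging O11 and C21; H22 and Si on the O11 face | C[Si]1(C)O[C@@]2(C(=O)OC(C)(C)C)[C@H](COc3ccc(OC)cc3)[C@@H]1[C@@]4(C[C@H](O[Si](C)(C)C(C)(C)C)C4)C[C@H]2O[Si](C)(C)C(C)(C)C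
F11 | step 11 | spiro[3.5]nonane diol with O11–H and C21–OH, the C21 hydroxyl trans to C23 | O[C@@]1(C(=O)OC(C)(C)C)[C@H](COc2ccc(OC)cc2)[C@@H](O)[C@@]3(C[C@H](O[Si](C)(C)C(C)(C)C)C3)C[C@H]1O[Si](C)(C)C(C)(C)C
F12 | step 11 | C21 triflate of F11 | O[C@@]1(C(=O)OC(C)(C)C)[C@H](COc2ccc(OC)cc2)[C@@H](OS(=O)(=O)C(F)(F)F)[C@@]3(C[C@H](O[Si](C)(C)C(C)(C)C)C3)C[C@H]1O[Si](C)(C)C(C)(C)C
F13 | step 18 | cage lactone with the (1Z,4E)-3-hydroxy-2-methyldodeca-1,4-dienyl chain on C22 (C10 carbinol, both epimers), O11–TMS | C[Si](C)(C)O[C@@]23C(=O)O[C@]4(C[C@H](O[Si](C)(C)C(C)(C)C)C[C@H]4[C@H]2/C=C(/C)C(O)/C=C/CCCCCCC)C[C@H]3O[Si](C)(C)C(C)(C)C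
F14 | step 18 | cage lactone with the (1Z,4E)-2-methyl-3-oxododeca-1,4-dienyl chain on C22, O11–TMS | C[Si](C)(C)O[C@@]23C(=O)O[C@]4(C[C@H](O[Si](C)(C)C(C)(C)C)C[C@H]4[C@H]2/C=C(/C)C(=O)/C=C/CCCCCCC)C[C@H]3O[Si](C)(C)C(C)(C)C
F15 | step 18 | cage lactone with the fused 2H-pyran, C10 methyl ketal bearing the (E)-non-1-enyl group | COC1(/C=C/CCCCCCC)O[C@@]23C(=O)O[C@]4(C[C@H](O[Si](C)(C)C(C)(C)C)C[C@H]4[C@H]2C=C1C)C[C@H]3O[Si](C)(C)C(C)(C)C
F16 | step 15 | cage lactone with 2,2-dibromovinyl on C22, O11–TMS | C[Si](C)(C)O[C@@]23C(=O)O[C@]4(C[C@H](O[Si](C)(C)C(C)(C)C)C[C@H]4[C@H]2C=C(Br)Br)C[C@H]3O[Si](C)(C)C(C)(C)C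
F17 | step 15 | cage lactone with (Z)-2-bromoprop-1-enyl on C22 (bromine cis to C22), O11–TMS | C[Si](C)(C)O[C@@]23C(=O)O[C@]4(C[C@H](O[Si](C)(C)C(C)(C)C)C[C@H]4[C@H]2/C=C(/C)Br)C[C@H]3O[Si](C)(C)C(C)(C)C
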